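**Retrosynthetic overview**

1. Target ⇐ desilylation ⇐ Mitsunobu esterification with inversion at C3 (silyl-protected caffeic acid) ⇐ 1β,3α-diol ⇐ hydroxyl-directed reduction of a 3α-hydroxy-1-ketone (eudesmane numbering: ring A = C1–C5, C10; ring B = C5–C10; C15 = exocyclic CH2).
2. Decalin ⇐ one intramolecular Diels–Alder reaction of an acyclic tetraene that forms C3–C4 and C5–C10 together; rings A and B arise in the same step, and no carbocycle exists before it.
3. Enabling feature: ring A carries oxygen on C1 and C3 (both flanking C2, next to quaternary C10) and an exocyclic methylene on C4 next to the ring-fusion C5–H. Read backwards, C3=C2–C1(O)=C10 is a 1-alkoxy-3-silyloxy diene and C15=C4=C5 an allene whose inner double bond is the dienophile; ring B (C6–C9, with the C7 and C8 stereocentres) is the tether.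
4. Tetraene ⇐ geometry-defining conjugate reduction/silylation of a cross-conjugated dienone ⇐ ynone from an α-methylene-γ-butyrolactone ⇐ catalytic asymmetric 2-(ethoxycarbonyl)allylation of (R)-2-isopropylhexa-4,5-dienal ⇐ Evans propargylation and Crabbé allene homologation.

Key step: step 10

Remark: ring compounds are named by eudesmane numbering (α = face opposite to the C10 methyl); acyl oxazolidinone 1 is taken as a purchased compound.

**Step 1**
Reactants: 1 (4R)-4-benzyl-3-(3-methylbutanoyl)-1,3-oxazolidin-2-one; 2 propargyl bromide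
Product: 4 (4R)-4-benzyl-3-[(2R)-2-(propan-2-yl)pent-4-ynoyl]-1,3-oxazolidin-2-one, via sodium enolate 3 (not isolated)
Conditions: NaN(SiMe3)2, THF, −78 °C; then propargyl bromide, −78 → −40 °C
Reagents that add atoms: none
Why: Evans asymmetric alkylation, in which the chelated (Z)-enolate 3 is attacked by the propargylic bromide on the face opposite to the benzyl group of the (4R) auxiliary, which should set C7 as R.

**Step 2**
Reactants: 4 (4R)-4-benzyl-3-[(2R)-2-(propan-2-yl)pent-4-ynoyl]-1,3-oxazolidin-2-one
Product: 5 (2R)-2-(propan-2-yl)pent-4-yn-1-ol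
Conditions: LiBH4, Et2O/THF, 0 °C; aqueous work-up
Reagents that add atoms: none
Why: Reductive cleavage of the N-acyl oxazolidinone by hydride attack at the exocyclic carbonyl should leave the alkyne and the stereocentre untouched and return the auxiliary.

**Step 3**
Reactants: 5 (2R)-2-(propan-2-yl)pent-4-yn-1-ol; 6 paraformaldehyde
Product: 8 (2R)-2-(propan-2-yl)hexa-4,5-dien-1-ol, via propargylic amine 7 (not isolated)
Conditions: (CH2O)n, CuI (0.5 equiv), dicyclohexylamine, 1,4-dioxane, reflux
Reagents that add atoms: none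
Why: Crabbé homologation, in which the copper-mediated Mannich reaction gives amine 7 and a retro-ene-type 1,5-hydride transfer then expels the imine and leaves the terminal allene C5=C4=C15, a sequence that tolerates a free hydroxyl.

**Step 4**
Reactants: 8 (2R)-2-(propan-2-yl)hexa-4,5-dien-1-ol
Product: 9 (2R)-2-(propan-2-yl)hexa-4,5-dienal
Conditions: Dess–Martin periodinane, CH2Cl2, 0 → 23 °C; used at once
Reagents that add atoms: none
Why: Dess–Martin oxidation is mild enough to spare the allene and should not epimerise the α-stereocentre when the aldehyde is carried on directly.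

**Step 5**
Reactants: 9 (2R)-2-(propan-2-yl)hexa-4,5-dienal; 10 ethyl 2-(bromomethyl)prop-2-enoate
Product: 13 (5S)-3-methylidene-5-[(3R)-2-methylhepta-5,6-dien-3-yl]oxolan-2-one, via silyl ether ester 11 (not isolated), via hydroxy ester 12 (not isolated)
Conditions: CrCl2 (10 mol %), chiral 1,8-bis(oxazolin-2-yl)carbazole ligand (12 mol %, enantiomer chosen for Si-face addition), Mn, Me3SiCl, i-Pr2NEt (cat.), THF, 23 °C; then 1 M HCl, THF
Reagents that add atoms: none
Why: Catalytic asymmetric Nozaki–Hiyama–Kishi 2-(alkoxycarbonyl)allylation, in which the allylchromium species adds through a closed transition state whose face is fixed by the tridentate ligand and not by the weak intrinsic bias of the α-branched aldehyde, should give the (S)-carbinol at C8, and the acid work-up lactonises the γ-hydroxy acrylate.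

**Step 6**
Reactants: 13 (5S)-3-methylidene-5-[(3R)-2-methylhepta-5,6-dien-3-yl]oxolan-2-one; 14 ethynylmagnesium bromide
Product: 15 (6S,7R)-6-hydroxy-4-methylidene-7-(propan-2-yl)undeca-9,10-dien-1-yn-3-one
Conditions: HC≡CMgBr (1.2 equiv), THF, −78 → −20 °C; then pH 7 buffer
Reagents that add atoms: none
Why: 1,2-Addition of the hard alkynyl Grignard reagent to the lactone carbonyl gives a tetrahedral magnesium hemiketal that should persist at low temperature and open to the ynone only on work-up, so that neither double addition nor conjugate addition to the methylene group should interfere (the product may equilibrate with its lactol).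

**Step 7**
Reactants: 15 (6S,7R)-6-hydroxy-4-methylidene-7-(propan-2-yl)undeca-9,10-dien-1-yn-3-one
Product: 16 (6S,7R)-6-[(tert-butyldimethylsilyl)oxy]-4-methylidene-7-(propan-2-yl)undeca-9,10-dien-1-yn-3-one
Conditions: t-BuMe2SiOTf, 2,6-lutidine, CH2Cl2, −78 °C
Reagents that add atoms: tert-butyldimethylsilyl trifluoromethanesulfonate CC(C)(C)[Si](C)(C)OS(=O)(=O)C(F)(F)F
Why: O-Silylation with a silyl triflate and a hindered pyridine base should trap the open-chain secondary alcohol without offering a nucleophile to the ynone.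

**Step 8**
Reactants: 16 (6S,7R)-6-[(tert-butyldimethylsilyl)oxy]-4-methylidene-7-(propan-2-yl)undeca-9,10-dien-1-yn-3-one
Product: 17 (1E,6S,7R)-6-[(tert-butyldimethylsilyl)oxy]-1-[(4-methoxyphenyl)methoxy]-4-methylidene-7-(propan-2-yl)undeca-1,9,10-trien-3-one
Conditions: 4-methoxybenzyl alcohol (1.1 equiv), DABCO (10 mol %), CH2Cl2, 0 → 23 °C
Reagents that add atoms: 4-methoxybenzyl alcohol COc1ccc(CO)cc1
Why: Amine-catalysed oxa-Michael addition of the alcohol to the terminal ynone, the most electrophilic acceptor present, should give the (E)-β-alkoxy enone as the thermodynamically preferred adduct.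

**Step 9**
Reactants: 17 (1E,6S,7R)-6-[(tert-butyldimethylsilyl)oxy]-1-[(4-methoxyphenyl)methoxy]-4-methylidene-7-(propan-2-yl)undeca-1,9,10-trien-3-one
Product: 19 (1E,3Z,6S,7R)-3,6-bis[(tert-butyldimethylsilyl)oxy]-1-[(4-methoxyphenyl)methoxy]-4-methyl-7-(propan-2-yl)undeca-1,3,9,10-tetraene, via lithium enolate 18 (not isolated)
Conditions: LiBH(s-Bu)3 (1.05 equiv), THF, −78 °C; then t-BuMe2SiOTf, −78 → 0 °C; chromatography on Et3N-deactivated silica
Reagents that add atoms: tert-butyldimethylsilyl trifluoromethanesulfonate CC(C)(C)[Si](C)(C)OS(=O)(=O)C(F)(F)F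
Why: Conjugate (1,4) hydride reduction with the bulky, non-chelating borohydride should attack the unsubstituted methylene terminus of the s-trans enone conformer (favoured because the 2-alkyl group avoids the acyl substituent), so that C9 ends cis to oxygen in enolate 18, and O-silylation traps this geometry (methyl inside, tether outside the diene).

**Step 10**
Reactants: 19 (1E,3Z,6S,7R)-3,6-bis[(tert-butyldimethylsilyl)oxy]-1-[(4-methoxyphenyl)methoxy]-4-methyl-7-(propan-2-yl)undeca-1,3,9,10-tetraene
Product: 20 1,8α-bis[(tert-butyldimethylsilyl)oxy]-3α-[(4-methoxyphenyl)methoxy]eudesma-1,4(15)-diene (5αH, 7β-isopropyl, 10β-methyl)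
Conditions: toluene (0.005 M), BHT, N,O-bis(trimethylsilyl)acetamide (5 mol %), base-washed sealed tube, 160 °C
Reagents that add atoms: none
Why: Thermal, concerted but asynchronous suprafacial [4π+2π] cycloaddition in which the electron-rich 1-alkoxy-3-silyloxy diene C3=C2–C1=C10 adds across the inner C4=C5 bond of the allene, driven by the raised diene HOMO and by release of cumulene strain, so that no activating group has to be removed afterwards. The closest known reaction type is the type 1 intramolecular Diels–Alder reaction of tethered diene–allenes (inner double bond reacting, exocyclic methylene left behind) and of 2-silyloxy dienes. Ring A (C10–C1–C2–C3–C4–C5) is closed by the cycloaddition itself and ring B by the C5–C10 bond across the four-carbon tether C6–C9, a six-membered closure through a chair-like tether. The trans ring fusion (C5, C10) should follow from the transition state with the tether outside the diene and C5–H under it, which the C1 silyloxy group enforces by clashing with C8/C9 in the alternative arrangement, and the inside methyl on C10 becomes the axial angular methyl. The absolute sense comes from C7 and C8, because only one diene face lets isopropyl and silyloxy both sit equatorial on the forming chair (the other face puts the C8 silyloxy group 1,3-diaxial to the C10 methyl), and C3 is fixed as 3α (trans to the C10 methyl) by the (E)-enol ether geometry and suprafacial addition. The step needs periselectivity for the inner allene bond (six- against seven-membered tether ring) and must outrun a 1,5-hydrogen shift of the inside methyl, which high dilution, base-washed glassware and a radical inhibitor should secure.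

**Step 11**
Reactants: 20 1,8α-bis[(tert-butyldimethylsilyl)oxy]-3α-[(4-methoxyphenyl)methoxy]eudesma-1,4(15)-diene
Product: 21 8α-[(tert-butyldimethylsilyl)oxy]-3α-[(4-methoxyphenyl)methoxy]eudesm-4(15)-en-1-one
Conditions: Bu4NF, AcOH (1:1), THF, −20 °C
Reagents that add atoms: none
Why: Fluoride-mediated silyl enol ether cleavage is far faster than cleavage of the secondary alkyl silyl ether and protonates C2 under nearly neutral conditions, which should avoid β-elimination of the axial C3 ether.

**Step 12**
Reactants: 21 8α-[(tert-butyldimethylsilyl)oxy]-3α-[(4-methoxyphenyl)methoxy]eudesm-4(15)-en-1-one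
Product: 22 8α-[(tert-butyldimethylsilyl)oxy]-3α-hydroxyeudesm-4(15)-en-1-one
Conditions: DDQ, CH2Cl2/pH 7 buffer (10:1), 0 °C; used crude
Reagents that add atoms: none
Why: Oxidative cleavage of the 4-methoxybenzyl ether by DDQ through the benzylic oxocarbenium ion runs at neutral pH and should leave the silyl ether, the ketone and the 1,1-disubstituted alkene untouched.

**Step 13**
Reactants: 22 8α-[(tert-butyldimethylsilyl)oxy]-3α-hydroxyeudesm-4(15)-en-1-one
Product: 23 8α-[(tert-butyldimethylsilyl)oxy]eudesm-4(15)-ene-1β,3α-diol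
Conditions: Me4NBH(OAc)3, MeCN/AcOH (1:1), −30 °C
Reagents that add atoms: none
Why: Evans–Saksena hydroxyl-directed reduction, in which the axial 3α-hydroxyl binds the acetoxyborohydride and delivers hydride intramolecularly to the α face of the C1 ketone through a chair-like six-membered transition state, should set the equatorial 1β alcohol (1,3-anti).

**Step 14**
Reactants: 24 caffeic acid
Product: 26 (E)-3-{3,4-bis[(tert-butyldimethylsilyl)oxy]phenyl}prop-2-enoic acid, via silyl ester 25 (not isolated)
Conditions: t-BuMe2SiCl, imidazole, DMF, 23 °C; then AcOH/THF/H2O (3:1:1), 23 °C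
Reagents that add atoms: tert-butyldimethylsilyl chloride CC(C)(C)[Si](C)(C)Cl
Why: Exhaustive silylation followed by selective hydrolysis of the labile silyl ester should give the phenol-protected acid needed as the Mitsunobu pronucleophile.

**Step 15**
Reactants: 23 8α-[(tert-butyldimethylsilyl)oxy]eudesm-4(15)-ene-1β,3α-diol; 26 (E)-3-{3,4-bis[(tert-butyldimethylsilyl)oxy]phenyl}prop-2-enoic acid
Product: 27 8α-[(tert-butyldimethylsilyl)oxy]-1β-hydroxyeudesm-4(15)-en-3β-yl (E)-3-{3,4-bis[(tert-butyldimethylsilyl)oxy]phenyl}prop-2-enoate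
Conditions: PPh3, DIAD, toluene, 0 → 23 °C
Reagents that add atoms: none
Why: Mitsunobu esterification, in which the axial allylic C3 oxyphosphonium ion is displaced by the carboxylate in an SN2 reaction from the open equatorial β direction, should invert C3 to the 3β ester while the neopentylic equatorial C1 hydroxyl next to quaternary C10 stays unreacted.

**Step 16**
Reactants: 27 8α-[(tert-butyldimethylsilyl)oxy]-1β-hydroxyeudesm-4(15)-en-3β-yl (E)-3-{3,4-bis[(tert-butyldimethylsilyl)oxy]phenyl}prop-2-enoate
Product: 28 (1R,3S,5S,7R,8S,10R)-1,8-dihydroxyeudesm-4(15)-en-3-yl (E)-3-(3,4-dihydroxyphenyl)prop-2-enoate (CNP0264533.1)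
Conditions: HF·pyridine, pyridine/THF, 0 → 23 °C
Reagents that add atoms: none
Why: Fluoride-mediated desilylation of the two aryl and the one alkyl silyl ether under mildly acidic conditions should spare the cinnamate ester, the catechol and the exocyclic alkene.

**Compound list**

1 | (4R)-4-benzyl-3-(3-methylbutanoyl)-1,3-oxazolidin-2-one | CC(C)CC(=O)N1[C@H](Cc2ccccc2)COC1=O | starting material
2 | propargyl bromide (3-bromoprop-1-yne) | C#CCBr | starting material
3 | sodium (Z)-enolate of 1 | CC(C)/C=C(\[O-])N1[C@H](Cc2ccccc2)COC1=O.[Na+] | intermediate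
4 | (4R)-4-benzyl-3-[(2R)-2-(propan-2-yl)pent-4-ynoyl]-1,3-oxazolidin-2-one | C#CC[C@H](C(C)C)C(=O)N1[C@H](Cc2ccccc2)COC1=O | intermediate
5 | (2R)-2-(propan-2-yl)pent-4-yn-1-ol | OC[C@@H](C(C)C)CC#C | intermediate
6 | paraformaldehyde (source of formaldehyde) | C=O | starting material
7 | (2R)-6-(dicyclohexylamino)-2-(propan-2-yl)hex-4-yn-1-ol | OC[C@@H](C(C)C)CC#CCN(C1CCCCC1)C1CCCCC1 | intermediate
8 | (2R)-2-(propan-2-yl)hexa-4,5-dien-1-ol | OC[C@@H](C(C)C)CC=C=C | intermediate
9 | (2R)-2-(propan-2-yl)hexa-4,5-dienal | O=C[C@@H](C(C)C)CC=C=C | intermediate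
10 | ethyl 2-(bromomethyl)prop-2-enoate | CCOC(=O)C(=C)CBr | starting material
11 | ethyl (4S,5R)-2-methylidene-5-(propan-2-yl)-4-[(trimethylsilyl)oxy]nona-7,8-dienoate | CCOC(=O)C(=C)C[C@H](O[Si](C)(C)C)[C@@H](C(C)C)CC=C=C | intermediate
12 | ethyl (4S,5R)-4-hydroxy-2-methylidene-5-(propan-2-yl)nona-7,8-dienoate | CCOC(=O)C(=C)C[C@H](O)[C@@H](C(C)C)CC=C=C | intermediate
13 | (5S)-3-methylidene-5-[(3R)-2-methylhepta-5,6-dien-3-yl]oxolan-2-one | C=C1C[C@H](OC1=O)[C@@H](C(C)C)CC=C=C | intermediate
14 | ethynylmagnesium bromide | C#C[Mg]Br | starting material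
15 | (6S,7R)-6-hydroxy-4-methylidene-7-(propan-2-yl)undeca-9,10-dien-1-yn-3-one | C#CC(=O)C(=C)C[C@H](O)[C@@H](C(C)C)CC=C=C | intermediate
16 | (6S,7R)-6-[(tert-butyldimethylsilyl)oxy]-4-methylidene-7-(propan-2-yl)undeca-9,10-dien-1-yn-3-one | C#CC(=O)C(=C)C[C@H](O[Si](C)(C)C(C)(C)C)[C@@H](C(C)C)CC=C=C | intermediate
17 | (1E,6S,7R)-6-[(tert-butyldimethylsilyl)oxy]-1-[(4-methoxyphenyl)methoxy]-4-methylidene-7-(propan-2-yl)undeca-1,9,10-trien-3-one | COc1ccc(CO/C=C/C(=O)C(=C)C[C@H](O[Si](C)(C)C(C)(C)C)[C@@H](C(C)C)CC=C=C)cc1 | intermediate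
18 | lithium (1E,3Z)-enolate from conjugate reduction of 17 | COc1ccc(CO/C=C/C([O-])=C(C)/C[C@H](O[Si](C)(C)C(C)(C)C)[C@@H](C(C)C)CC=C=C)cc1.[Li+] | intermediate
19 | (1E,3Z,6S,7R)-3,6-bis[(tert-butyldimethylsilyl)oxy]-1-[(4-methoxyphenyl)methoxy]-4-methyl-7-(propan-2-yl)undeca-1,3,9,10-tetraene | COc1ccc(CO/C=C/C(O[Si](C)(C)C(C)(C)C)=C(C)/C[C@H](O[Si](C)(C)C(C)(C)C)[C@@H](C(C)C)CC=C=C)cc1 | intermediate
20 | 1,8α-bis[(tert-butyldimethylsilyl)oxy]-3α-[(4-methoxyphenyl)methoxy]eudesma-1,4(15)-diene | C=C1[C@H](OCc3ccc(OC)cc3)C=C(O[Si](C)(C)C(C)(C)C)[C@]2(C)C[C@H](O[Si](C)(C)C(C)(C)C)[C@@H](C(C)C)C[C@@H]12 | intermediate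
21 | 8α-[(tert-butyldimethylsilyl)oxy]-3α-[(4-methoxyphenyl)methoxy]eudesm-4(15)-en-1-one | C=C1[C@H](OCc3ccc(OC)cc3)CC(=O)[C@]2(C)C[C@H](O[Si](C)(C)C(C)(C)C)[C@@H](C(C)C)C[C@@H]12 | intermediate
22 | 8α-[(tert-butyldimethylsilyl)oxy]-3α-hydroxyeudesm-4(15)-en-1-one | C=C1[C@H](O)CC(=O)[C@]2(C)C[C@H](O[Si](C)(C)C(C)(C)C)[C@@H](C(C)C)C[C@@H]12 | intermediate
23 | 8α-[(tert-butyldimethylsilyl)oxy]eudesm-4(15)-ene-1β,3α-diol | C=C1[C@H](O)C[C@@H](O)[C@]2(C)C[C@H](O[Si](C)(C)C(C)(C)C)[C@@H](C(C)C)C[C@@H]12 | intermediate
24 | caffeic acid | O=C(O)/C=C/c1ccc(O)c(O)c1 | starting material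
25 | tert-butyldimethylsilyl (E)-3-{3,4-bis[(tert-butyldimethylsilyl)oxy]phenyl}prop-2-enoate | CC(C)(C)[Si](C)(C)OC(=O)/C=C/c1ccc(O[Si](C)(C)C(C)(C)C)c(O[Si](C)(C)C(C)(C)C)c1 | intermediate
26 | (E)-3-{3,4-bis[(tert-butyldimethylsilyl)oxy]phenyl}prop-2-enoic acid | O=C(O)/C=C/c1ccc(O[Si](C)(C)C(C)(C)C)c(O[Si](C)(C)C(C)(C)C)c1 | intermediate
27 | 8α-[(tert-butyldimethylsilyl)oxy]-1β-hydroxyeudesm-4(15)-en-3β-yl (E)-3-{3,4-bis[(tert-butyldimethylsilyl)oxy]phenyl}prop-2-enoate | C=C1[C@@H](OC(=O)/C=C/c3ccc(O[Si](C)(C)C(C)(C)C)c(O[Si](C)(C)C(C)(C)C)c3)C[C@@H](O)[C@]2(C)C[C@H](O[Si](C)(C)C(C)(C)C)[C@@H](C(C)C)C[C@@H]12 | intermediate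
28 | (1R,3S,5S,7R,8S,10R)-1,8-dihydroxyeudesm-4(15)-en-3-yl (E)-3-(3,4-dihydroxyphenyl)prop-2-enoate | C=C1[C@@H](OC(=O)/C=C/c2ccc(O)c(O)c2)C[C@@H](O)[C@]2(C)C[C@H](O)[C@@H](C(C)C)C[C@@H]12 | target

**Step count and risks**

Total step count: 16. Longest linear sequence: 15 steps (steps 1–13, 15 and 16; step 14 is a one-step side branch).

Steps most likely to fail:

Step 10. The cycloaddition may be outrun by a 1,5-hydrogen shift of the inside C10 methyl or by allene dimerisation, and the ring fusion may come out partly cis. The fallback sets out from 19 and returns to 20 by a transition-metal-catalysed intramolecular diene–allene [4+2] cycloaddition (Ni(cod)2 or [RhCl(cod)]2 with P(O-2-biphenylyl)3, THF, 25–60 °C, the metal being chosen for reaction at the inner allene bond). This runs through oxidative cyclisation to a metallacycle and reductive elimination instead of a concerted thermal transition state, and so avoids the temperatures at which hydrogen shifts set in. It makes no compound outside the compound list (F0).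

Step 9. Hydride may add through the s-cis conformer, or the enolate may isomerise before silylation, so that the enol ether geometry (and with it the ring fusion in step 10) is eroded; 1,2-reduction may also compete. The fallback sets out from 17. The same conjugate reduction, quenched with aqueous NH4Cl, gives the saturated α-methyl ketone F1 (both C4 epimers, which converge). Soft enolisation of it (t-BuMe2SiOTf, Et3N, CH2Cl2, prolonged so that the enol ether isomers equilibrate) is under thermodynamic instead of kinetic control and should enrich 19, the isomer with the larger chain cis to the silyloxy group and the methyl cis to the vinyl group. The minor isomer cannot reach a trans-fused adduct and is removed after step 10.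

Step 15. Elimination of the axial oxyphosphonium ion to a diene, SN2′ attack at C15, partial retention through an allyl cation, or reaction at the C1 hydroxyl may compete with clean inversion. The fallback sets out from 23 and replaces the inversion by oxidation and reduction. Selective oxidation of the less hindered axial allylic C3 alcohol (Dess–Martin periodinane, 1 equiv, NaHCO3, CH2Cl2, −20 °C) gives the 1β-hydroxy-4(15)-en-3-one F2. Luche reduction (NaBH4, CeCl3·7H2O, MeOH, −78 °C; axial hydride attack from the α face) gives the equatorial 3β alcohol, the 1β,3β-diol F3. Steglich esterification with acid 26 (EDC·HCl, DMAP, CH2Cl2) at the more accessible allylic C3 hydroxyl returns to 27.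

**Further compounds**

F0 | step 10 | none | none
F1 | step 9 | (1E,6S,7R)-6-[(tert-butyldimethylsilyl)oxy]-1-[(4-methoxyphenyl)methoxy]-4-methyl-7-(propan-2-yl)undeca-1,9,10-trien-3-one (C4 epimers) | COc1ccc(CO/C=C/C(=O)C(C)C[C@H](O[Si](C)(C)C(C)(C)C)[C@@H](C(C)C)CC=C=C)cc1
F2 | step 15 | 8α-[(tert-butyldimethylsilyl)oxy]-1β-hydroxyeudesm-4(15)-en-3-one | C=C1C(=O)C[C@@H](O)[C@]2(C)C[C@H](O[Si](C)(C)C(C)(C)C)[C@@H](C(C)C)C[C@@H]12
F3 | step 15 | 8α-[(tert-butyldimethylsilyl)oxy]eudesm-4(15)-ene-1β,3β-diol | C=C1[C@@H](O)C[C@@H](O)[C@]2(C)C[C@H](O[Si](C)(C)C(C)(C)C)[C@@H](C(C)C)C[C@@H]12
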